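Compound numbers follow the steps below. Labdane numbering is used for the bicycle: ring A = C1–C5 and C10, ring B = C5–C10.

## The problem

Compound 26 is a 5,10-cis-fused labdane in which ring B carries five contiguous stereocentres, C5, C6, C8, C9 and C10; C10 is an all-carbon quaternary centre and C8 a tertiary carbinol. The C10 methyl group, H5, the C6 acetoxy group, the C8 methyl group and the C9 side chain all lie on one face of ring B, the convex face of the cis-decalin. C10 has no neighbour that could direct it and must be set by a catalyst; it can then govern C5 in the ring closure, and the folded bicycle can govern C9, C6 and C8 in turn. The side chain ends in an (E)-trisubstituted enoic acid that has to be freed in the presence of a secondary acetate, so hydroxide is excluded at the end. The tertiary C8 alcohol can dehydrate or, once C13 is a ketone, close onto it under acid; β-hydroxy ketones in ring B can eliminate or cleave by retro-aldol reaction; C5 and C9 can epimerise whenever a carbonyl stands next to them. The hardest bond is C4–C5, which joins the quaternary C4 to a carbon that also neighbours quaternary C10 and is out of reach of any SN2 alkylation. The same bond offers the opening: C5 is the α-carbon of the C6 oxygen function, so C4 can be a tertiary carbocation and C5=C6 an enol silane, and their union closes ring A.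

## Retrosynthesis

**C13=C14 (26 ⇒ 25 ⇒ 24 ⇒ 23).** The acid is masked as an allyl ester (25), the acetate is removed (24), and the enoate double bond is cut back to the methyl ketone 23 by a phosphonate olefination. An enoate carried through earlier steps would not survive the organometallic reagents, and a side-chain halide already containing it would eliminate through its acidic γ-protons. The allyl ester can be cleaved under neutral conditions that leave the acetate. Acylation is placed after olefination because the free hydroxy ketone 23 could form a hemiketal that competes for the acylating agent. The forward steps must give the (E)-olefin and must acylate the secondary but not the tertiary alcohol.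

**C8–CH3 (23 ⇒ 22 ⇒ 21).** The tertiary carbinol is cut at its methyl group, leading through the ketal 22 to the β-hydroxy ketone 21. Hydration of a C7=C8 or exocyclic C8 olefin would have to bring oxygen to the concave face. A carbon nucleophile instead enters from the convex face and leaves the oxygen where 26 has it. 21 has one stereocentre fewer and no acid-sensitive carbinol. The forward reaction needs a non-basic methyl nucleophile and convex-face attack.

**C6–O (21 ⇒ 19).** 21 is the formal hydrate of enone 19, so the C6–O bond is cut and assigned to a conjugate addition of a boron nucleophile followed by oxidation. Hydroboration of a C6=C7 olefin beside the C8 carbinol would tend to place boron at C7, next to the oxygenated carbon. Hydride reduction of a C6 ketone from the convex face would give the wrong epimer. In 19 the enone polarity fixes the position and C4 on the neighbouring C5 fixes the face.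

**C9–C11 (19 ⇒ 14 + 17; 17 ⇒ 15).** The side chain is detached at C9–C11, giving enone 14 and iodide 17, which carries C11–C13 and C16 as a masked methyl ketone and comes in one step from 15. The C6=C7 double bond of 14 closes C7 to enolisation so that only C9 can be alkylated, later accepts the C6 oxygen, and holds the C8 carbonyl. Direct Michael addition of the dienolate to 15 was set aside because cross-conjugated dienolates and enones tend to give double Michael (bicyclo[2.2.2]octanone) products. The forward step asks a hindered enolate to react with a primary iodide on the convex face.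

**Carbonyl transposition (14 ⇒ 13 ⇒ 11 ⇒ 10 ⇒ 8).** No skeletal bond is cut. The carbonyl is moved from C8 back to C6 through allylic alcohol 13, epoxy ketone 11 and enone 10 to the saturated ketone 8. These four steps are the price for having the carbonyl at C6, where the ring closure needs it; a C6 ketone itself cannot direct chemistry at C9. The forward sequence is dehydrogenation, nucleophilic epoxidation, Wharton transposition and oxidation.

**C4–C5 (8 ⇒ 7).** The central cut opens ring A between C4 and C5, giving the monocyclic enol silane 7 with a tertiary methyl ether at the end of a three-carbon tether on C10. Cutting C1–C10 or C5–C10 instead would leave a quaternary centre to be made inside a ring. Cutting C4–C5 removes one ring and one stereocentre and leaves a single stereocentre in 7. The forward step must form a bond between two fully substituted neighbourhoods and must give the cis fusion.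

**C1–C10 (7 ⇒ 3 + 4; 3 ⇒ 1).** The tether is detached from C10, which leads to enone 4 and the Grignard reagent from bromide 3, itself one step from bromo olefin 1. A catalytic asymmetric conjugate addition sets C10, and trapping of the resulting enolate gives the enol double bond toward C5, which deprotonation of the corresponding ketone would not give. The forward step needs high enantioselectivity and clean O-silylation.

## Roads not taken

**Alternative 1:** Ring B is cut at C6–C7 and C7 is exchanged for a ring oxygen, so the precursor is a bicyclic pyranoid acetal with an exocyclic enol ether at C8. In the forward sense, catalytic Hg(OCOCF3)2 (divalent mercury) in aqueous acetone hydrates the enol ether, the acetal opens to a C6 aldehyde and a C7-mercurio C8 ketone, and an aldol reaction closes the carbocycle to A1.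
- Merit: A1 is identical with 21, so it arrives with the C6 hydroxyl, the C8 ketone and the side chain in place. The chosen route needs six steps (4–7, 9 and 10) to go from 8 to 21; in this respect the alternative is better.
- Weak points: the step forms none of the difficult bonds. C4–C5, quaternary C10 and the C9 stereocentre must all be present in the oxacyclic precursor, whose construction on a non-carbohydrate scaffold would be long. The C6 carbinol is set in a reversible aldol reaction beside the congested C5, the β-hydroxy ketone may eliminate under the Lewis-acidic conditions, and C9 lies next to the new ketone.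
- Comparison: the chosen plan answers the better endgame with a three-step, catalyst-controlled entry to the bicycle and with substituents added one at a time to a rigid cis-decalin.

**Alternative 2:** Ring B is cut at C9–C10. A C9 vinyl iodide on a chain attached to C5 of a ring A cyclohexene adds to zerovalent palladium (from Pd(OAc)2 and PPh3, with Ag2CO3), the vinylpalladium inserts the C10=C1 olefin in a 6-exo mode, and β-hydride elimination gives A2.
- Merits: quaternary C10 and the ring fusion are made in one event, and syn insertion across a ring olefin can only give the cis fusion. C6 and C8 are fully functionalised in A2. A hydrogenation directed by the C8 hydroxyl could later set C9 and saturate C1=C2 together, so the sequence after the key step would be shorter than in the chosen plan.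
- Weak points: the stereochemical load is moved to an open chain. C5, C6 and the tertiary C8 carbinol must be set by acyclic control beside the neopentyl C4; absolute configuration must come from an enantioenriched ring A piece with an epimerisable allylic C5 centre; and a stereodefined trisubstituted vinyl iodide is required. The insertion must create a quaternary carbon beside the branched C5, and slow insertion invites reduction of the carbon–iodine bond or olefin migration.
- Comparison: the chosen plan places the only catalyst-controlled step at the first C–C bond and then relies on the shape of the bicycle; it concedes the longer functionalisation of ring B.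

**Alternative 3:** Ring A is cut at C1–C10 and C4–C5 together. Diene A5 (4-methylpenta-1,3-diene) adds across the methyl-bearing double bond of quinone A4 (2-methoxy-6-methyl-1,4-benzoquinone) under a chiral oxazaborolidinium triflimide (a prolinol-derived oxazaborolidine protonated by HNTf2), giving A3.
- Merits: one step from simple materials forms two bonds, both ring-fusion centres (cis by the endo-suprafacial addition) and quaternary C10 with absolute control, and ring B arrives oxidised at C6, C8 and C9. On front-end step economy this road is better than the chosen one.
- Weak points: A5 carries a cis-methyl group at its terminus, which disfavours the s-cis conformation and makes the diene sluggish. The bond to C5 must form at the fully substituted diene terminus. After the cycloaddition, A3 has two carbonyls and a vinylogous ester to differentiate: the C9 carbonyl beside C10 must become a CH bearing the side chain with defined configuration, C8 must change from an enol ether carbon to a methyl carbinol, and C2=C3 must be reduced. C5 lies between a carbonyl and two quaternary carbons and can epimerise throughout.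
- Comparison: the chosen plan makes the same C4–C5 bond intramolecularly through a cation, where steric demand at C4 is not an obstacle, and leaves ring B with a single carbonyl to be worked on. It pays with the four-step transposition.

Key step: step 3

Assumption: the antipode of the chiral imidazolinium salt (both derive from commercial leucinol) is chosen that gives the (S) centre of 7; "syn" and "anti" mean on the face of, and opposite to, the C10 methyl group, the syn face being the convex face of the cis-decalin.

## Route

Step 1
Reactants: 1 5-bromo-2-methylpent-2-ene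
Product: 3 5-bromo-2-methoxy-2-methylpentane, via acetoxy(5-bromo-2-methoxy-2-methylpentan-3-yl)mercury 2 (not isolated)
Conditions: Hg(OAc)2, MeOH, rt; then NaBH4, aq NaOH, 0 °C
Reagents that add atoms: methanol (CO)
Why: Markovnikov alkoxymercuration–demercuration: methanol opens the mercurinium ion at the tertiary carbon, NaBH4 replaces mercury by hydrogen, and the primary bromide survives the brief, cold treatment. A methyl ether is chosen because it tolerates Grignard formation yet is ionised by TiCl4 in step 3.

Step 2
Reactants: 3 5-bromo-2-methoxy-2-methylpentane; 4 3-methylcyclohex-2-en-1-one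
Product: 7 (S)-{[3-(4-methoxy-4-methylpentyl)-3-methylcyclohex-1-en-1-yl]oxy}trimethylsilane, via (4-methoxy-4-methylpentyl)magnesium bromide 5 (not isolated), via bromomagnesium enolate 6 (not isolated)
Conditions: Mg, Et2O, reflux; then Cu(OTf)2 (3 mol %), 1-mesityl-3-[1-(hydroxymethyl)-3-methylbutyl]-4,5-dihydroimidazolium hexafluorophosphate (4 mol %), Et2O, 0 °C, slow addition of 4; then Me3SiCl, Et3N, DMPU, 0 °C to rt; non-aqueous work-up
Reagents that add atoms: chlorotrimethylsilane (C[Si](C)(C)Cl)
Why: Copper-catalysed asymmetric conjugate addition of a Grignard reagent to a β-substituted cyclic enone: the copper–carbene complex formed in the flask delivers the alkyl group to one face of 4 and creates quaternary C10 under catalyst control. O-Silylation of the magnesium enolate fixes the enol double bond toward the new quaternary carbon (C5=C6), a regiochemistry that deprotonation of the ketone would not give.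

Step 3
Reactants: 7 (S)-{[3-(4-methoxy-4-methylpentyl)-3-methylcyclohex-1-en-1-yl]oxy}trimethylsilane
Product: 8 (4aS,8aS)-4a,8,8-trimethyloctahydronaphthalen-1(2H)-one (cis-fused; C6 ketone)
Conditions: TiCl4 (1.1 equiv), CH2Cl2, −78 to −40 °C; aq NaHCO3
Reagents that add atoms: none
Why: TiCl4 takes the methoxide from the tertiary ether and leaves the C4 carbocation, which is captured by the nucleophilic carbon C5 of the C5=C6 enol silane; chloride then removes the silyl group and the C6 ketone appears. The closest known reaction type is the Lewis-acid-mediated α-tert-alkylation of silyl enol ethers by tertiary alkyl halides, ethers or esters (an SN1 alkylation), including its intramolecular form. Ring A closes in a six-membered mode in which the enol double bond stays outside the new ring (6-enolexo) and the cationic carbon is the ring terminus, through a chair-like transition state. The one new stereocentre, C5, is controlled by C10: the three-carbon tether hangs from C10 and the new bond must form along the π-axis of the enol, so the cation can reach C5 only on the face where the tether lies, which gives the cis fusion (H5 syn to the C10 methyl group). Regioselectivity (C5, not C7) is secured by the position of the enol double bond fixed in step 2; O-alkylation would need an eight-membered ring and should not compete. The step also needs C–C bond formation to outrun loss of a proton from the cation and protodesilylation, which low temperature and a full equivalent of Lewis acid favour. The SN1 character is what allows a quaternary carbon to be joined to a carbon that itself neighbours a quaternary centre.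

Step 4
Reactants: 8 (4aS,8aS)-4a,8,8-trimethyloctahydronaphthalen-1(2H)-one
Product: 10 (4aS,8aS)-4a,8,8-trimethyl-4a,5,6,7,8,8a-hexahydronaphthalen-1(4H)-one (C6 ketone, C7=C8), via C6 trimethylsilyl enol ether 9 (not isolated)
Conditions: LiN(iPr)2 (LDA), THF, −78 °C; Me3SiCl; then Pd(OAc)2 (10 mol %), O2 (1 atm), DMSO, rt
Reagents that add atoms: none
Why: Saegusa–Ito oxidation: kinetic deprotonation occurs at the C7 methylene because the C5 methine is buried between two quaternary carbons, and palladation of the enol silane followed by β-hydride elimination gives the C7=C8 enone. C5 is not touched.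

Step 5
Reactants: 10 (4aS,8aS)-4a,8,8-trimethyl-4a,5,6,7,8,8a-hexahydronaphthalen-1(4H)-one
Product: 11 7,8-epoxide of 10 (7,8-epoxy C6 ketone; oxirane oxygen syn, C5 and C10 unchanged)
Conditions: 30% aq H2O2, NaOH, MeOH, 0 °C
Reagents that add atoms: hydrogen peroxide (OO)
Why: Weitz–Scheffer nucleophilic epoxidation: hydroperoxide adds to the unhindered C8 and the enolate closes the oxirane, expected on the convex face. The epoxide configuration is of no consequence because both centres are cleared in steps 6 and 7; cold, brief exposure to base limits enolisation toward C5.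

Step 6
Reactants: 11 7,8-epoxy C6 ketone
Product: 13 (2S,4aS,8aS)-5,5,8a-trimethyl-1,2,4a,5,6,7,8,8a-octahydronaphthalen-2-ol (C8 alcohol, C6=C7), via C6 hydrazone of the epoxy ketone 12 (not isolated)
Conditions: N2H4·H2O, AcOH (cat.), MeOH, 0 °C to rt
Reagents that add atoms: none
Why: Wharton transposition: the C6 hydrazone opens the oxirane to a vinyl diazene that loses N2, leaving the C6=C7 olefin and the C8 alcohol. The carbinol configuration follows the epoxide and is removed in step 7.

Step 7
Reactants: 13 (2S,4aS,8aS)-5,5,8a-trimethyl-1,2,4a,5,6,7,8,8a-octahydronaphthalen-2-ol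
Product: 14 (4aS,8aS)-5,5,8a-trimethyl-4a,5,6,7,8,8a-hexahydronaphthalen-2(1H)-one (C8 ketone, C6=C7)
Conditions: Dess–Martin periodinane, NaHCO3, CH2Cl2, rt
Reagents that add atoms: none
Why: Dess–Martin oxidation of a secondary allylic alcohol under buffered conditions gives the transposed enone without moving the double bond or disturbing C5.

Step 8
Reactants: 15 but-3-en-2-one
Product: 17 2-(2-iodoethyl)-2-methyl-1,3-dioxolane, via 4-iodo-2-(trimethylsilyloxy)but-2-ene 16 (not isolated)
Conditions: NaI, Me3SiCl, MeCN, 0 °C to rt; then ethane-1,2-diol, rt
Reagents that add atoms: sodium iodide ([Na+].[I-]); ethane-1,2-diol (OCCO)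
Why: Conjugate addition of iodide from Me3SiI made in the flask gives the β-iodo silyl enol ether, which the diol converts into the ketal; this is a known one-flask route to β-halo ketals.

Step 9
Reactants: 14 (4aS,8aS)-5,5,8a-trimethyl-4a,5,6,7,8,8a-hexahydronaphthalen-2(1H)-one; 17 2-(2-iodoethyl)-2-methyl-1,3-dioxolane
Product: 19 (1S,4aS,8aR)-5,5,8a-trimethyl-1-[2-(2-methyl-1,3-dioxolan-2-yl)ethyl]-4a,5,6,7,8,8a-hexahydronaphthalen-2(1H)-one (side chain at C9 syn), via lithium dienolate of the enone 18 (not isolated)
Conditions: LiN(iPr)2, THF, −78 °C; 17, DMPU, −78 to −20 °C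
Reagents that add atoms: none
Why: Kinetic α′-alkylation of a cyclohexenone: the base removes a C9 proton (C7 is vinylic, and the γ-proton at C5 is reached only on equilibration) and the cross-conjugated enolate is alkylated at C9 by the primary iodide. The electrophile should enter axially on the convex face, away from the C1 methylene that ring A holds under ring B, which places C11 syn to the C10 methyl group.

Step 10
Reactants: 19 (1S,4aS,8aR)-5,5,8a-trimethyl-1-[2-(2-methyl-1,3-dioxolan-2-yl)ethyl]-4a,5,6,7,8,8a-hexahydronaphthalen-2(1H)-one
Product: 21 (1S,4S,4aS,8aR)-4-hydroxy-5,5,8a-trimethyl-1-[2-(2-methyl-1,3-dioxolan-2-yl)ethyl]octahydronaphthalen-2(1H)-one (C6 hydroxyl syn, C8 ketone), via C6 pinacol boronate 20 (not isolated)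
Conditions: B2pin2, CuCl (5 mol %), Xantphos (5 mol %), NaOtBu (10 mol %), MeOH (2 equiv), THF, rt; then NaBO3·4H2O, THF/H2O, rt
Reagents that add atoms: sodium perborate ([Na+].[Na+].O[B-]1(O)OO[B-](O)(O)OO1)
Why: Copper-catalysed β-borylation of an enone followed by oxidation of the C–B bond with retention is a formal hydration that places oxygen at C6 by the polarity of the enone. The boryl–copper species should add trans to C4, the bulky substituent on the adjacent C5, which is again the convex face, so the hydroxyl ends syn to H5 and the C10 methyl; the mild perborate oxidation avoids elimination of the β-hydroxy ketone.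

Step 11
Reactants: 21 (1S,4S,4aS,8aR)-4-hydroxy-5,5,8a-trimethyl-1-[2-(2-methyl-1,3-dioxolan-2-yl)ethyl]octahydronaphthalen-2(1H)-one
Product: 23 4-[(1S,2S,4S,4aS,8aR)-2,4-dihydroxy-2,5,5,8a-tetramethyldecahydronaphthalen-1-yl]butan-2-one, via dioxolane diol 22 (not isolated)
Conditions: MeLi, CeCl3, THF, −78 °C; then 1 M HCl, THF, rt
Reagents that add atoms: methyllithium ([Li]C); water (O)
Why: Organocerium 1,2-addition: the weakly basic reagent adds to the hindered, enolisable C8 ketone without retro-aldol cleavage or elimination, one equivalent being consumed by the C6 hydroxyl. Methyl should enter equatorially from the convex face because the axial path on the other face is blocked by the syn-axial C1 methylene, giving the C8 methyl syn and the hydroxyl anti to the C10 methyl; dilute acid then frees the C13 ketone.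

Step 12
Reactants: 23 4-[(1S,2S,4S,4aS,8aR)-2,4-dihydroxy-2,5,5,8a-tetramethyldecahydronaphthalen-1-yl]butan-2-one
Product: 24 allyl (2E)-5-[(1S,2S,4S,4aS,8aR)-2,4-dihydroxy-2,5,5,8a-tetramethyldecahydronaphthalen-1-yl]-3-methylpent-2-enoate
Conditions: (EtO)2P(O)CH2CO2CH2CH=CH2, NaH, THF, 0 to 50 °C
Reagents that add atoms: allyl diethylphosphonoacetate (C=CCOC(=O)CP(=O)(OCC)OCC)
Why: Horner–Wadsworth–Emmons olefination of a methyl ketone is expected to favour the (E)-enoate, with the larger chain trans to the ester; any (Z)-isomer is removed by chromatography. The phosphonate anion is too weak a base to deprotonate the alcohols, and olefination before acylation avoids a hemiketal between the C8 hydroxyl and the C13 ketone.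

Step 13
Reactants: 24 allyl (2E)-5-[(1S,2S,4S,4aS,8aR)-2,4-dihydroxy-2,5,5,8a-tetramethyldecahydronaphthalen-1-yl]-3-methylpent-2-enoate
Product: 25 allyl (2E)-5-[(1S,2S,4S,4aS,8aR)-4-acetoxy-2-hydroxy-2,5,5,8a-tetramethyldecahydronaphthalen-1-yl]-3-methylpent-2-enoate
Conditions: Ac2O, pyridine, DMAP (cat.), CH2Cl2, 0 °C to rt
Reagents that add atoms: acetic anhydride (CC(=O)OC(C)=O)
Why: Nucleophile-catalysed O-acylation distinguishes the secondary C6 alcohol from the tertiary C8 alcohol, which does not react under these conditions.

Step 14
Reactants: 25 allyl (2E)-5-[(1S,2S,4S,4aS,8aR)-4-acetoxy-2-hydroxy-2,5,5,8a-tetramethyldecahydronaphthalen-1-yl]-3-methylpent-2-enoate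
Product: 26 (2E)-5-[(1S,2S,4S,4aS,8aR)-4-acetoxy-2-hydroxy-2,5,5,8a-tetramethyldecahydronaphthalen-1-yl]-3-methylpent-2-enoic acid (CNP0221670.1)
Conditions: Pd(PPh3)4 (5 mol %), morpholine, THF, rt; acidic work-up
Reagents that add atoms: none
Why: Tsuji–Trost-type deallylation: zerovalent palladium ionises the allyl ester to a π-allyl complex that morpholine intercepts, releasing the acid under neutral conditions that spare the acetate, the tertiary alcohol and the olefin geometry.

## Compound list

1 | 5-bromo-2-methylpent-2-ene | CC(C)=CCCBr | starting material
2 | acetoxy(5-bromo-2-methoxy-2-methylpentan-3-yl)mercury (racemic) | COC(C)(C)C(CCBr)[Hg]OC(C)=O | intermediate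
3 | 5-bromo-2-methoxy-2-methylpentane | COC(C)(C)CCCBr | intermediate
4 | 3-methylcyclohex-2-en-1-one | CC1=CC(=O)CCC1 | starting material
5 | (4-methoxy-4-methylpentyl)magnesium bromide | COC(C)(C)CCC[Mg]Br | intermediate
6 | bromomagnesium (S)-3-(4-methoxy-4-methylpentyl)-3-methylcyclohex-1-en-1-olate | Br[Mg]OC1=C[C@@](C)(CCCC(C)(C)OC)CCC1 | intermediate
7 | (S)-{[3-(4-methoxy-4-methylpentyl)-3-methylcyclohex-1-en-1-yl]oxy}trimethylsilane | C[Si](C)(C)OC1=C[C@@](C)(CCCC(C)(C)OC)CCC1 | intermediate
8 | (4aS,8aS)-4a,8,8-trimethyloctahydronaphthalen-1(2H)-one | O=C1CCC[C@]2(C)CCCC(C)(C)[C@H]12 | intermediate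
9 | trimethyl{[(4aS,8aS)-4a,8,8-trimethyl-3,4,4a,5,6,7,8,8a-octahydronaphthalen-1-yl]oxy}silane | C[Si](C)(C)OC1=CCC[C@]2(C)CCCC(C)(C)[C@H]12 | intermediate
10 | (4aS,8aS)-4a,8,8-trimethyl-4a,5,6,7,8,8a-hexahydronaphthalen-1(4H)-one | O=C1C=CC[C@]2(C)CCCC(C)(C)[C@H]12 | intermediate
11 | 7,8-epoxide of 10, oxirane oxygen syn to the C10 methyl | O=C1[C@H]2O[C@H]2C[C@]3(C)CCCC(C)(C)[C@H]13 | intermediate
12 | C6 hydrazone of 11 | NN=C1[C@H]2O[C@H]2C[C@]3(C)CCCC(C)(C)[C@H]13 | intermediate
13 | (2S,4aS,8aS)-5,5,8a-trimethyl-1,2,4a,5,6,7,8,8a-octahydronaphthalen-2-ol | C1=C[C@@H](O)C[C@]2(C)CCCC(C)(C)[C@H]12 | intermediate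
14 | (4aS,8aS)-5,5,8a-trimethyl-4a,5,6,7,8,8a-hexahydronaphthalen-2(1H)-one | C1=CC(=O)C[C@]2(C)CCCC(C)(C)[C@H]12 | intermediate
15 | but-3-en-2-one | CC(=O)C=C | starting material
16 | 4-iodo-2-(trimethylsilyloxy)but-2-ene | CC(O[Si](C)(C)C)=CCI | intermediate
17 | 2-(2-iodoethyl)-2-methyl-1,3-dioxolane | CC1(CCI)OCCO1 | intermediate
18 | lithium dienolate of 14 (C8 enolate toward C9) | C1=CC(O[Li])=C[C@]2(C)CCCC(C)(C)[C@H]12 | intermediate
19 | (1S,4aS,8aR)-5,5,8a-trimethyl-1-[2-(2-methyl-1,3-dioxolan-2-yl)ethyl]-4a,5,6,7,8,8a-hexahydronaphthalen-2(1H)-one | C1=CC(=O)[C@@H](CCC3(C)OCCO3)[C@]2(C)CCCC(C)(C)[C@H]12 | intermediate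
20 | C6 pinacol boronate of the C8 ketone (boron syn to the C10 methyl) | B1(OC(C)(C)C(C)(C)O1)[C@H]2CC(=O)[C@@H](CCC4(C)OCCO4)[C@]3(C)CCCC(C)(C)[C@H]23 | intermediate
21 | (1S,4S,4aS,8aR)-4-hydroxy-5,5,8a-trimethyl-1-[2-(2-methyl-1,3-dioxolan-2-yl)ethyl]octahydronaphthalen-2(1H)-one | O[C@H]1CC(=O)[C@@H](CCC3(C)OCCO3)[C@]2(C)CCCC(C)(C)[C@H]12 | intermediate
22 | (1S,2S,4S,4aS,8aR)-2,5,5,8a-tetramethyl-1-[2-(2-methyl-1,3-dioxolan-2-yl)ethyl]decahydronaphthalene-2,4-diol | O[C@H]1C[C@](C)(O)[C@@H](CCC3(C)OCCO3)[C@]2(C)CCCC(C)(C)[C@H]12 | intermediate
23 | 4-[(1S,2S,4S,4aS,8aR)-2,4-dihydroxy-2,5,5,8a-tetramethyldecahydronaphthalen-1-yl]butan-2-one | O[C@H]1C[C@](C)(O)[C@@H](CCC(C)=O)[C@]2(C)CCCC(C)(C)[C@H]12 | intermediate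
24 | allyl (2E)-5-[(1S,2S,4S,4aS,8aR)-2,4-dihydroxy-2,5,5,8a-tetramethyldecahydronaphthalen-1-yl]-3-methylpent-2-enoate | O[C@H]1C[C@](C)(O)[C@@H](CC/C(C)=C/C(=O)OCC=C)[C@]2(C)CCCC(C)(C)[C@H]12 | intermediate
25 | allyl (2E)-5-[(1S,2S,4S,4aS,8aR)-4-acetoxy-2-hydroxy-2,5,5,8a-tetramethyldecahydronaphthalen-1-yl]-3-methylpent-2-enoate | CC(=O)O[C@H]1C[C@](C)(O)[C@@H](CC/C(C)=C/C(=O)OCC=C)[C@]2(C)CCCC(C)(C)[C@H]12 | intermediate
26 | (2E)-5-[(1S,2S,4S,4aS,8aR)-4-acetoxy-2-hydroxy-2,5,5,8a-tetramethyldecahydronaphthalen-1-yl]-3-methylpent-2-enoic acid | CC(=O)O[C@H]1C[C@](C)(O)[C@@H](CC/C(C)=C/C(=O)O)[C@]2(C)CCCC(C)(C)[C@H]12 | target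

## Step count and least certain steps

Total: 14 steps. Longest linear sequence: 13 steps (steps 1–7 and 9–14 from 1); step 8 prepares the side-chain iodide 17.

**Step 3 (key step).** The tertiary cation may lose a proton to give olefins, and the acid set free may then protodesilylate the enol silane before the C–C bond forms; both are favoured by the steric congestion around C4 and C5. Prolonged contact of the product with the Lewis acid may also equilibrate the ring fusion at C5.

**Step 2.** O-Silylation of the magnesium enolate may be incomplete, or the trimethylsilyl enol ether may hydrolyse during isolation, which would lose the regiochemical information. Uncatalysed background addition of this ether-bearing Grignard reagent may also erode the enantioselectivity. Fallback: the enolate from 3 and 4 is trapped with Ac2O to give (S)-3-(4-methoxy-4-methylpentyl)-3-methylcyclohex-1-en-1-yl acetate F1, which can be purified. MeLi (2 equiv, THF, 0 °C) then cleaves it to the regiodefined lithium enolate, and Me3SiCl gives 7.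

**Step 6.** Hydrazone formation at the hindered C6 carbonyl may be slow, which lets hydrazine open the oxirane or lets the diazene decompose by other paths. Fallback from 11: isomerisation with Pd(PPh3)4 and dppe (zerovalent palladium, toluene, 80 °C) gives (4aS,8aS)-4a,8,8-trimethylhexahydronaphthalene-1,3(2H,4H)-dione F2. Methanol, HC(OMe)3 and TsOH convert it into (4aS,8aS)-3-methoxy-4a,8,8-trimethyl-4a,5,6,7,8,8a-hexahydronaphthalen-1(4H)-one F3, the alcohol attacking the less hindered C8 carbonyl. Reduction of the C6 carbonyl with iBu2AlH and aqueous acid then gives 14 directly, where the route is rejoined.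

**Step 9.** Alkylation of an enolate carbon next to quaternary C10 by a non-activated iodide may be sluggish. Proton transfer to the extended dienolate (with scrambling at C5) and elimination of HI from 17 may then compete, and the facial preference may be incomplete. Fallback from 14: condensation with Me2NNH2 (AcOH cat., EtOH, reflux) gives the N,N-dimethylhydrazone of 14 F4. Its more nucleophilic azaenolate (LiN(iPr)2, THF, −78 to 0 °C) is alkylated with 17 to give the N,N-dimethylhydrazone of 19 F5, and hydrolysis (aq CuCl2, THF, pH 7 buffer) returns 19.

**Step 11.** Facial selectivity at C8 may be poor, because the syn side chain on C9 hinders the equatorial approach that the C1 methylene otherwise enforces.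

## Further compounds

F1 | step 2 | (S)-3-(4-methoxy-4-methylpentyl)-3-methylcyclohex-1-en-1-yl acetate | CC(=O)OC1=C[C@@](C)(CCCC(C)(C)OC)CCC1
F2 | step 6 | (4aS,8aS)-4a,8,8-trimethylhexahydronaphthalene-1,3(2H,4H)-dione | O=C1CC(=O)C[C@]2(C)CCCC(C)(C)[C@H]12
F3 | step 6 | (4aS,8aS)-3-methoxy-4a,8,8-trimethyl-4a,5,6,7,8,8a-hexahydronaphthalen-1(4H)-one | O=C1C=C(OC)C[C@]2(C)CCCC(C)(C)[C@H]12
F4 | step 9 | N,N-dimethylhydrazone of 14 | C1=CC(=NN(C)C)C[C@]2(C)CCCC(C)(C)[C@H]12
F5 | step 9 | N,N-dimethylhydrazone of 19 | C1=CC(=NN(C)C)[C@@H](CCC3(C)OCCO3)[C@]2(C)CCCC(C)(C)[C@H]12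
A1 | alternative 1 | (1S,4S,4aS,8aR)-4-hydroxy-5,5,8a-trimethyl-1-[2-(2-methyl-1,3-dioxolan-2-yl)ethyl]octahydronaphthalen-2(1H)-one | O[C@H]1CC(=O)[C@@H](CCC3(C)OCCO3)[C@]2(C)CCCC(C)(C)[C@H]12
A2 | alternative 2 | cis-fused octalin with C6 tert-butyldimethylsilyloxy, C8 methyl carbinol, C9 exocyclic 3,3-(ethylenedioxy)butylidene and C1=C2 olefin | CC(C)(C)[Si](C)(C)O[C@H]1C[C@](C)(O)/C(=C/CC3(C)OCCO3)[C@]2(C)C=CCC(C)(C)[C@H]12
A3 | alternative 3 | cis-2-methoxy-5,5,8a-trimethyl-4a,5,8,8a-tetrahydronaphthalene-1,4-dione | O=C1C=C(OC)C(=O)[C@]2(C)CC=CC(C)(C)[C@H]12
A4 | alternative 3 | 2-methoxy-6-methyl-1,4-benzoquinone | COC1=CC(=O)C=C(C)C1=O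
A5 | alternative 3 | 4-methylpenta-1,3-diene | CC(C)=CC=C
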